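In the earlier run birch the target stops near 33.3% of the starting material charged, so 66.7% is a leftover that no reading shows. In elm, with more second substrate, the stop falls to 25.6%.

| setting | birch | elm | dusk | midnight | winter | noon |
|---|---|---|---|---|---|---|
| starting material | 0.050 M | 0.050 M | 0.050 M | 0.050 M | 0.050 M | 0.050 M |
| coupling partner | 0.95 equiv | 0.95 equiv | 0.950 equiv (fed, over 40 min) | 0.950 equiv (fed, over 40 min) | 0.950 equiv | 0.950 equiv |
| second substrate | 2 equiv | 3 equiv | 2.00 equiv | 2.00 equiv | 2.00 equiv (in portions, 2, over 40 min) | 2.00 equiv |
| protic impurity | 1 mM | 1 mM | 1.00 mM | 1.00 mM | 1.00 mM | 1.00 mM |
| temperature | 100 °C | 100 °C |  | 100 °C | 100 °C | 100 °C |
| remark | run made earlier | run made earlier | the addition at 80 °C, then warmed to 100 °C; the feed brings no volume worth counting | all else is in the flask from the start; the feed brings no volume worth counting | first portion at the start, last at 40 min | everything together at the start |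
| time |  |  | 50 min | 50 min | 50 min | 50 min |

- birch (time / min: target / %): 8.00: 32.4; 15.0: 33.7; 20.0: 33.4; 30.0: 33.2; 40.0: 33.1; 50.0: 33.3
- elm (time / min: target / %): 0.833: 14.0; 2.50: 22.1; 4.00: 24.8; 6.00: 25.4; 10.0: 25.9; 12.0: 25.1; 15.0: 25.9

(each reading ± 0.3 percentage points)

- what was read earlier has a scatter of 0.3 percentage points, one standard deviation
- a reading or a percentage of target counts all its forms, free or not
- the earlier runs do not show what temperature does; that part of a forecast is a guess

* the flask that comes out highest in amount of target, in percent of the starting material charged, or "all alike" when all lie within 1.5 percentage points (dusk / midnight / winter / noon / all alike)
* target at the end, in percent of the starting material charged, dusk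
* target at the end, in percent of the starting material charged, midnight
* target at the end, in percent of the starting material charged, winter
* target at the end, in percent of the starting material charged, noon

The readings do not say which species is shared. The reckoning here wagers that starting material is shared, taken by coupling partner and second substrate side by side. One dimensionless number then describes a flask:

share number = selectivity factor × partner present ÷ second substrate present

target share = share number ÷ (1 + share number)

"Present" means the mean while starting material lives, and that mean needs the answer, so the first answer goes back in. Birch reads 1.06 and elm 1.10. Their mean, 1.08, is the reading taken for the selectivity factor: the rate at which the partner takes starting material over the rate at which the second substrate takes it, at equal concentration.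

Noon repeats birch's charges, so it carries birch's reading. Winter opens with half of the second substrate, so its share number is 1.03, and one round gives 1.00, a target share of 50.0%.

The fed flasks test the number, since their partner present is not the charge. Elm's first reading gives starting material a mean life of 1.05 min. Reckoned against second substrate by itself at midnight's charge, that life of starting material becomes 2.12 min, far shorter than the feed. Midnight's partner present is therefore the charge times life over feed time:

first round: share number 0.0272

second round, second substrate down a quarter: share number 0.0483, target share 4.61%

Dusk gets a similarly low figure, its temperature being a guess.

The forecast names winter, with 33% for dusk, 33% for midnight, 48.5% for winter and 33.3% for noon, holding that both runs “fit the coupling partner being shared”. The two reckonings part on the fed flasks, where this one stands far below the forecast; on winter this one stands a little above it.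

The flasks give 7.59% in dusk, 4.36% in midnight, 48.6% in winter and 33.2% in noon, with winter highest.

    starting material + coupling partner → target (k = 0.0950 /M/s, Ea = 84.0 kJ/mol)
    second substrate + coupling partner → second product (k = 0.00140 /M/s, Ea = 84.0 kJ/mol)
    starting material + second substrate → cross product (k = 0.0800 /M/s, Ea = 59.0 kJ/mol)
    coupling partner + target ⇌ idle adduct, settled at all times (K = 13.0 /M, ΔH = 23.0 kJ/mol)
    starting material + protic impurity → quenched substrate (k = 0.280 /M/s, Ea = 65.0 kJ/mol)
    (constants at 100 °C)

Midnight ends with 93.9% of its starting material as cross product. Without the step from starting material and second substrate to cross product, the gap in target between winter and midnight shrinks from 44 percentage points to 9 points. The selectivity factor 1.08 serves a neighbour of winter charged with 1.20 equiv of second substrate: its share number, 1.71, goes round to 1.65, a target share of 62.3%, and that flask gives 60.2%.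

All runs were generated by integration with constants of no real substance; scatter was added.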